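## The problem

Nakijiquinone M (30) is a 2-hydroxy-5-(3-methylbutylamino)-1,4-benzoquinone joined through the C11 methylene to the quaternary C9 of a bicyclic sesquiterpene. Drimane numbering is used throughout: ring A is C1–C5 and C10, ring B is C5–C10. The decalin has three adjacent stereocentres, C8 (S, methyl), C9 (R, methyl and C11) and C10 (S, hydrogen). H8, H10 and C11 lie on one face and the two methyl groups on the other. C9 is the only centre that can be made on its own with reliable absolute control, so it has to direct C10 and C8. Ring A has no stereocentre, but its C4 gem-dimethyl group sits beside the trisubstituted C5=C6 alkene. That alkene must be placed regiospecifically, and strong acid would move it to C5=C10 and destroy C10. The quinone, a vinylogous acid and vinylogous amide, will not survive enolates, cuprates, hydrogenation or strong base, so it must be released at the end from a masked arene. The feature that opens the molecule is that C10 and C5 can be read as the β and α carbons of a ring B enone with its carbonyl at C6. If C7=C8 is unsaturated as well, ring B is a flat 4,4-disubstituted cyclohexa-2,5-dienone whose only stereocentre is C9, whose two alkenes differ by the C8 methyl group, and onto which C1–C4 can be added as a diene with a leaving oxygen on C4.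

## Retrosynthesis

The C–N bond of 30 is cut first. The amine 29 displaces methoxide from the vinylogous ester 28 by addition–elimination, which keeps the nitrogen out of all earlier steps. 28 goes back through the dimethoxyquinone 27 to the tetramethoxyarene 26. The arene tolerates organolithium, cuprate, Lewis acid and hydrogenation chemistry, and its symmetry allows only one para-quinone on oxidative demethylation. The forward steps need an oxidant that spares the C5=C6 alkene and a hydrolysis that selects the methoxy group beside the alkyl substituent.

In 26 the C6–H bond and one C4–CH3 bond are cut together. The enol triflate 25 fixes the alkene position, and 25 arises from conjugate methylation of the C4=C5 enone 23 followed by O-sulfonylation of the C5=C6 enolate that the addition creates. Dehydration or hydrazone routes from a C6 ketone would favour C6=C7 instead. 23 lacks the quaternary C4. The forward step asks a cuprate to add to a tetrasubstituted but s-cis (alkylidenecyclohexanone-type) enone.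

The C8–H bond is cut next, giving the cross-conjugated dienone 22. C8 is set at this stage on purpose. With C5 trigonal, ring B is a half-chair with H10 and the C9 methyl group axial on opposite faces and C11 equatorial. Hydrogen should then arrive on the face of C11 and leave the C8 methyl group equatorial, cis to the C9 methyl group, which is also the more stable epimer. In a cis-fused precursor with a saturated, fully substituted C4, the ring folds so that the benzyl group is axial beside C8, and the C8 epimer would be expected. The cost is that the trisubstituted C7=C8 alkene must be reduced beside the tetrasubstituted C4=C5 alkene.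

22 is related to 21 by loss of silanol across C4–C5 (E1cB from a β-silyloxy ketone), and 21 to 20 by saturation of the only unhindered alkene, C2=C3. These two steps are the price of a diene that carries its own leaving group.

20 is a cyclohexene with a ketone on the ring carbon next to the oxygen-bearing carbon, the pattern of a Diels–Alder adduct. Cutting C1–C10 and C4–C5 gives the dienone 17 and the diene 19. Other two-bond cuts of ring A give no stabilised pair of fragments. A two-step annulation (conjugate addition, then aldol) needs the same facial control but does not close the ring in one operation. The simplification is large: 17 has one ring and one stereocentre, 19 has none. The forward reaction must choose the unsubstituted alkene of 17, the face of the C9 methyl group, and the orientation in which the CH2 terminus of 19 bonds to C10.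

19 is the silyl dienol ether of the deconjugated ketone 18, chosen so that the proton removed is the doubly activated one. 17 is the dehydrogenation product of enone 14. 14 is opened at its alkene (aldol condensation) to the 1,5-diketone 13; the one concern is which ketone acts as the nucleophile. 13 is the hydrolysis product of the methyl adduct of the bicyclic lactam 11.

In 11 both new bonds at the quaternary carbon are cut: benzylation of 9 with bromide 4, and methylation of the parent lactam 7, the condensation product of 5 and 6. The second alkylation in this lactam class takes place anti to the angular methyl group, so methyl first and benzyl second gives the C9 configuration of 30 from natural 5. Bromide 4 comes from arene 1 through aryllithium 2 and alcohol 3.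

## Roads not taken

Alternative 1: The cut runs through C4–C5 and C9–C10 of a normal drimane. The (2E,6E)-farnesyl arene A1, one C–C bond away from the lithiated arene 2, would be protonated at its terminal alkene by a chiral Lewis-acid-assisted Brønsted acid (SnCl4 with a BINOL monoether) or a squalene–hopene cyclase. Both rings close in one cascade and proton loss from the C8 cation gives the drim-7-ene A2.
- Merits: two rings, two C–C bonds and the absolute configuration come in one step from an achiral precursor, in a route perhaps a third as long as the one chosen.
- Weak points: A2 is not the skeleton of 30. It has the methyl group on C10 and hydrogen on C9, so a second cationic step must move H9 to C8, the C10 methyl to C9 and H5 to C10 before H6 is lost. The suprafacial 1,2-shifts would give the right relative configuration at C8, C9 and C10, but nothing tells the cascade to stop there. Proton loss from the C10 cation (to the tetrasubstituted C5=C10 alkene) and onward migration of a C4 methyl group to C5 are the usual exits. Enantioselectivity is also less secure when the cyclisation is not ended by an arene.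
- Comparison: in step count this road is clearly better. The chosen plan sets against it that each stereocentre and the alkene position are fixed by a separate, directed operation.

Alternative 2: The C9–C10 bond is traded for the C6–O bond of the δ-lactone A3. Its ring holds C9 (with the benzyl group), C8 (methyl), C7 and C6, and C6 carries the 6,6-dimethylcyclohexenyl ring A. The silyl ketene acetal of A3 would rearrange through the boat transition state that the lactone enforces (Ireland–Claisen), forming C9–C10 as C6–O breaks and giving the acid A4 with the C5=C6 alkene in place.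
- Merits: the ketene acetal geometry is fixed by the ring, so the two centres of A3 are transferred to C9 and C10. The bond to the quaternary carbon is made by a sigmatropic shift. The alkene needs no enol triflate, and C8 needs no hydrogenation. On these points it is better than the chosen plan.
- Weak points: A3 has two stereocentres (methyl trans to the cyclohexenyl group) that must themselves be made enantioselectively, so the problem is moved, not solved. The shift must join a fully substituted ketene acetal carbon to a ring alkene carbon through a boat. The carboxyl group on the neopentyl C9 must then be reduced to methyl in about three further steps.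
- Comparison: the length would be similar. The chosen plan has C9 from an established auxiliary alkylation with its methyl group already at the final oxidation level.

Alternative 3: The quinone ring is grown on C11 at the end. The cyclobutenone A5 (C11 on the carbon next to the carbonyl, methoxy next to the carbinol carbon, a Z-2-ethoxyvinyl group on the carbinol carbon) would open on heating to a dienylketene. Six-electron electrocyclisation and tautomerisation give the hydroquinone A6, which is then oxidised, hydrolysed at the methoxy group and aminated at the ethoxy-bearing carbon.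
- Merits: neutral thermal conditions, a substitution pattern fixed by construction, a mild hydroquinone oxidation in place of oxidative demethylation beside the C5=C6 alkene, and late access to analogues. On these points it is better than steps 16 to 18.
- Weak points: it leaves the real difficulty, the C8–C9–C10 triad and ring A, untouched. A5 needs the finished decalin as a carbon nucleophile at the neopentyl C11, which is hard to form and to add. It puts three to four more steps at the end of the longest sequence.
- Comparison: the chosen plan introduces C11 and the masked quinone together in one alkylation (step 5) and relies on the arene being inert up to step 16.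

Key step: step 10

Remarks on the chemistry:
- Pent-4-en-2-one (18) is taken as purchasable. It is preferred to the conjugated isomer, which would lose a C1 methyl proton on soft enolisation.
- The enolate of 9 is assumed to be alkylated on the face away from the angular C8a methyl group, as is general for this lactam class.

## Route

Step 1
Reactants: 1 1,2,4,5-tetramethoxybenzene
Product: 3 (2,3,5,6-tetramethoxyphenyl)methanol, via 2,3,5,6-tetramethoxyphenyllithium 2 (not isolated)
Conditions: n-BuLi, TMEDA, THF, 0 °C; (CH2O)n, 0 °C → rt
Reagents that add atoms: formaldehyde (from paraformaldehyde), C=O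
Why: Directed ortho-lithiation removes a ring proton flanked by two methoxy groups, and the aryllithium is hydroxymethylated by formaldehyde. The two ring hydrogens are equivalent, so only one mono-adduct can form.

Step 2
Reactants: 3 (2,3,5,6-tetramethoxyphenyl)methanol
Product: 4 3-(bromomethyl)-1,2,4,5-tetramethoxybenzene
Conditions: PBr3, CH2Cl2, 0 °C
Reagents that add atoms: phosphorus tribromide, BrP(Br)Br
Why: Standard conversion of a benzylic alcohol into the bromide through its bromophosphite; the electron-rich bromide is used without chromatography.

Step 3
Reactants: 5 L-valinol; 6 5-oxohexanoic acid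
Product: 7 (3S,8aR)-8a-methyl-3-(propan-2-yl)hexahydro-5H-oxazolo[3,2-a]pyridin-5-one
Conditions: toluene, reflux, Dean–Stark
Reagents that add atoms: none
Why: Cyclocondensation of an amino alcohol with a δ-keto acid forms the amide and the N,O-ketal with azeotropic removal of water. The angular centre C8a is set under thermodynamic control by the valinol centre, with isopropyl and angular methyl on the same convex face.

Step 4
Reactants: 7 (3S,8aR)-8a-methyl-3-(propan-2-yl)hexahydro-5H-oxazolo[3,2-a]pyridin-5-one
Product: 9 (3S,8aR)-6,8a-dimethyl-3-(propan-2-yl)hexahydro-5H-oxazolo[3,2-a]pyridin-5-one (C6 epimers), via lithium enolate 8 (not isolated)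
Conditions: LiN(i-Pr)2, THF, −78 °C; MeI
Reagents that add atoms: iodomethane, CI
Why: Lactam enolate alkylation; the epimer composition at C6 does not matter because this carbon is made planar again in step 5.

Step 5
Reactants: 9 (3S,8aR)-6,8a-dimethyl-3-(propan-2-yl)hexahydro-5H-oxazolo[3,2-a]pyridin-5-one; 4 3-(bromomethyl)-1,2,4,5-tetramethoxybenzene
Product: 11 (3S,6R,8aR)-6,8a-dimethyl-3-(propan-2-yl)-6-(2,3,5,6-tetramethoxybenzyl)hexahydro-5H-oxazolo[3,2-a]pyridin-5-one, via lithium enolate 10 (not isolated)
Conditions: LiN(i-Pr)2, THF, −78 → 0 °C; then 4, −78 → −20 °C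
Reagents that add atoms: none
Why: Second alkylation of the bicyclic lactam enolate, in which the electrophile enters on the face opposite the angular C8a methyl group. With methyl introduced first and the benzyl group second, the quaternary centre is 6R, the future C9. A benzylic bromide is reactive enough for a tetrasubstituted enolate.

Step 6
Reactants: 11 (3S,6R,8aR)-6,8a-dimethyl-3-(propan-2-yl)-6-(2,3,5,6-tetramethoxybenzyl)hexahydro-5H-oxazolo[3,2-a]pyridin-5-one
Product: 13 (3R)-3-methyl-3-(2,3,5,6-tetramethoxybenzyl)heptane-2,6-dione, via lithium hemiaminal alkoxide 12 (not isolated)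
Conditions: MeLi, THF, −78 → 0 °C; then aq Bu4N·H2PO4, EtOH, reflux
Reagents that add atoms: methyllithium, [Li]C; water, O
Why: 1,2-Addition of MeLi to the tertiary lactam gives a hemiaminal alkoxide that does not collapse before work-up, so no second addition occurs. Buffered hydrolysis then releases both ketones and the auxiliary. The quaternary centre has no α-hydrogen and cannot epimerise.

Step 7
Reactants: 13 (3R)-3-methyl-3-(2,3,5,6-tetramethoxybenzyl)heptane-2,6-dione
Product: 14 (4R)-3,4-dimethyl-4-(2,3,5,6-tetramethoxybenzyl)cyclohex-2-en-1-one
Conditions: pyrrolidine, AcOH, toluene, 80 °C; aq AcOH work-up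
Reagents that add atoms: none
Why: Amine-mediated intramolecular aldol condensation, as in the ring closure of a Robinson annulation. The enamine can form only at the unhindered C6 ketone, and its terminal carbon closes the six-membered ring onto the C2 ketone beside the quaternary carbon (6-enolendo-exo-trig). Dehydration gives the conjugated enone.

Step 8
Reactants: 14 (4R)-3,4-dimethyl-4-(2,3,5,6-tetramethoxybenzyl)cyclohex-2-en-1-one
Product: 17 (4S)-3,4-dimethyl-4-(2,3,5,6-tetramethoxybenzyl)cyclohexa-2,5-dien-1-one, via lithium dienolate 15 (not isolated), via trimethylsilyl dienol ether 16 (not isolated)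
Conditions: LiN(i-Pr)2, THF, −78 °C; Me3SiCl; then Pd(OAc)2 (10 mol %), O2, DMSO, rt
Reagents that add atoms: none
Why: Saegusa–Ito dehydrogenation: kinetic deprotonation at C6 gives the cross-conjugated silyl dienol ether, divalent palladium adds at C6 and β-hydride loss from C5 gives the second alkene. The quaternary C4 blocks any tautomerisation to a phenol. The descriptor changes from R to S only because the priorities change.

Step 9
Reactants: 18 pent-4-en-2-one
Product: 19 tert-butyl(dimethyl)[(2Z)-penta-2,4-dien-2-yloxy]silane
Conditions: t-BuMe2SiOTf, Et3N, Et2O, 0 °C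
Reagents that add atoms: tert-butyldimethylsilyl trifluoromethanesulfonate, CC(C)(C)[Si](C)(C)OS(=O)(=O)C(F)(F)F
Why: Soft enolisation: O-silylation followed by loss of the doubly activated C3 proton gives the conjugated 2-silyloxy-2,4-diene, expected mainly as the Z isomer as for other methyl ketones. The geometry has no consequence for the route because C4 becomes trigonal in step 12.

Step 10
Reactants: 17 (4S)-3,4-dimethyl-4-(2,3,5,6-tetramethoxybenzyl)cyclohexa-2,5-dien-1-one; 19 tert-butyl(dimethyl)[(2Z)-penta-2,4-dien-2-yloxy]silane
Product: 20 cis-fused 8-(tert-butyldimethylsilyloxy)-3,4,8-trimethyl-4-(2,3,5,6-tetramethoxybenzyl)-4a,5,8,8a-tetrahydronaphthalen-1(4H)-one (drimane numbering: C6 ketone, C2=C3 and C7=C8 alkenes; H5, H10, C11 and the C4 silyloxy group on one face, the C9 and C4 methyl groups on the other)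
Conditions: ZnCl2 (1 equiv), 19 (3 equiv), CH2Cl2, −20 °C → rt
Reagents that add atoms: none
Why: ZnCl2 binds the dienone carbonyl and the electron-rich diene adds across the unsubstituted alkene in a concerted, asynchronous, normal-demand [4+2] cycloaddition, the C1–C10 bond (CH2 terminus to the enone β-carbon) running ahead of the C4–C5 bond. The closest known reactions are Diels–Alder additions of 4,4-disubstituted cyclohexa-2,5-dienones to 1-silyloxybuta-1,3-dienes. Ring A closes as a six-membered carbocycle by suprafacial addition to both partners, which makes the ring fusion cis. C10 is controlled by C9: the diene approaches the flat ring on the face of the C9 methyl group, away from the benzyl group whose aryl ring covers the other face, so C1 ends cis to the C9 methyl and H10 cis to C11. C5 follows from suprafacial addition and C4 from the endo transition state of the Z-diene; both are erased in steps 12 and 14, so only the C9/C10 relation has to be right. Site selectivity rests on the C8 methyl group, which makes the other alkene a β,β-disubstituted and much poorer dienophile. Orientation rests on the silyloxy donor, which puts the largest HOMO coefficient on the CH2 terminus and gives the ortho adduct with oxygen β to the ketone. The tert-butyldimethylsilyl ether is chosen so that the β-silyloxy ketone survives ZnCl2 and work-up.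

Step 11
Reactants: 20 cis-fused Diels–Alder adduct
Product: 21 cis-fused 8-(tert-butyldimethylsilyloxy)-3,4,8-trimethyl-4-(2,3,5,6-tetramethoxybenzyl)-4a,5,6,7,8,8a-hexahydronaphthalen-1(4H)-one (configuration as in 20, C2–C3 saturated)
Conditions: H2 (1 atm), RhCl(PPh3)3 (5 mol %), benzene, rt
Reagents that add atoms: none
Why: Homogeneous hydrogenation with RhCl(PPh3)3 reduces the cis-disubstituted isolated alkene and leaves the hindered, conjugated, trisubstituted C7=C8 alkene untouched. No stereocentre is formed.

Step 12
Reactants: 21 cis-fused dihydro adduct
Product: 22 3,4,8-trimethyl-4-(2,3,5,6-tetramethoxybenzyl)-4a,5,6,7-tetrahydronaphthalen-1(4H)-one (drimane numbering: C4=C5 and C7=C8 alkenes, C6 ketone; H10 cis to C11)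
Conditions: DBU, toluene, 80 °C
Reagents that add atoms: none
Why: E1cB elimination of a β-silyloxy ketone: enolisation towards C5 and loss of silanolate give the tetrasubstituted C4=C5 enone. H10 is on a carbon attached to the α-carbon and is not activated, so C10 keeps its configuration.

Step 13
Reactants: 22 cross-conjugated dienone
Product: 23 (8S,9R,10S; drimane numbering) 3,4,8-trimethyl-4-(2,3,5,6-tetramethoxybenzyl)-3,4,4a,5,6,7-hexahydronaphthalen-1(2H)-one (C4=C5 enone; C8 and C9 methyl groups cis; H8 and H10 cis to C11)
Conditions: H2 (1 atm), Pd/C, EtOAc, rt, stopped after one equivalent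
Reagents that add atoms: none
Why: Catalytic hydrogenation takes the trisubstituted enone alkene in preference to the tetrasubstituted one. With C5 trigonal, ring B is a half-chair with the C9 methyl group axial on the lower face and C11 equatorial, so hydrogen is delivered from the face of C11. The C8 methyl group ends equatorial and cis to the C9 methyl group, which is also the more stable epimer.

Step 14
Reactants: 23 C4=C5 enone
Product: 25 (8S,9R,10S; drimane numbering) 3,4,8,8-tetramethyl-4-(2,3,5,6-tetramethoxybenzyl)-2,3,4,4a,5,6,7,8-octahydronaphthalen-1-yl trifluoromethanesulfonate, via lithium enolate 24 (not isolated)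
Conditions: Me2CuLi (from CuI, MeLi), Et2O, 0 °C; then N-(5-chloropyridin-2-yl)bis(trifluoromethanesulfonyl)imide, THF, 0 °C → rt
Reagents that add atoms: lithium dimethylcuprate, [Li+].C[Cu-]C; N-(5-chloropyridin-2-yl)bis(trifluoromethanesulfonyl)imide, O=S(=O)(N(c1ccc(Cl)cn1)S(=O)(=O)C(F)(F)F)C(F)(F)F
Why: Conjugate addition of a methyl cuprate to an s-cis alkylidenecyclohexanone-type enone (as with pulegone) creates the C4 gem-dimethyl group and gives the C5=C6 enolate regiospecifically. The enolate is trapped on oxygen by the triflimide. No stereocentre is formed.

Step 15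
Reactants: 25 enol triflate
Product: 26 3-{[(1R,2S,8aS)-1,2,5,5-tetramethyl-1,2,3,5,6,7,8,8a-octahydronaphthalen-1-yl]methyl}-1,2,4,5-tetramethoxybenzene
Conditions: Pd(OAc)2 (5 mol %), PPh3, HCO2H, n-Bu3N, DMF, 60 °C
Reagents that add atoms: none
Why: Palladium-catalysed formate reduction of an enol triflate: oxidative addition to zerovalent palladium, exchange of triflate for formate, loss of CO2 and reductive elimination of the C6–H bond. The alkene stays at C5=C6 under these non-acidic conditions.

Step 16
Reactants: 26 tetramethoxyarene
Product: 27 2,5-dimethoxy-3-{[(1R,2S,8aS)-1,2,5,5-tetramethyl-1,2,3,5,6,7,8,8a-octahydronaphthalen-1-yl]methyl}cyclohexa-2,5-diene-1,4-dione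
Conditions: (NH4)2Ce(NO3)6, MeCN–H2O, 0 °C
Reagents that add atoms: water, O
Why: Oxidative demethylation of a 1,4-dimethoxyarene by tetravalent cerium; by the symmetry of the ring both para pairs give the same 2,5-dimethoxyquinone. The arene is oxidised far faster than the trisubstituted alkene at 0 °C.

Step 17
Reactants: 27 dimethoxyquinone
Product: 28 2-hydroxy-5-methoxy-3-{[(1R,2S,8aS)-1,2,5,5-tetramethyl-1,2,3,5,6,7,8,8a-octahydronaphthalen-1-yl]methyl}cyclohexa-2,5-diene-1,4-dione
Conditions: KOH, MeOH–H2O, rt; then aq HCl
Reagents that add atoms: potassium hydroxide, [K+].[OH-]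
Why: Addition–elimination of hydroxide at the vinylogous ester beside the alkyl group, the regiochemistry established for 3-alkyl-2,5-dimethoxybenzoquinones of this family. The product is a vinylogous acid whose anion resists a second hydrolysis.

Step 18
Reactants: 28 hydroxy(methoxy)quinone; 29 3-methylbutan-1-amine
Product: 30 nakijiquinone M
Conditions: 29, NaHCO3, EtOH–H2O, rt
Reagents that add atoms: none
Why: Addition–elimination of the primary amine at the remaining vinylogous ester carbon gives the vinylogous amide. This is the standard last step from methoxyquinones to aminoquinones of this class, and the mild conditions leave the decalin stereocentres and the alkene untouched.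

## Compound list

1 | 1,2,4,5-tetramethoxybenzene | COc1cc(OC)c(OC)cc1OC | starting material
2 | 2,3,5,6-tetramethoxyphenyllithium | COc1cc(OC)c(OC)c([Li])c1OC | intermediate (not isolated)
3 | (2,3,5,6-tetramethoxyphenyl)methanol | COc1cc(OC)c(OC)c(CO)c1OC | intermediate
4 | 3-(bromomethyl)-1,2,4,5-tetramethoxybenzene | COc1cc(OC)c(OC)c(CBr)c1OC | intermediate
5 | L-valinol, (S)-2-amino-3-methylbutan-1-ol | CC(C)[C@H](N)CO | starting material
6 | 5-oxohexanoic acid | CC(=O)CCCC(=O)O | starting material
7 | (3S,8aR)-8a-methyl-3-(propan-2-yl)hexahydro-5H-oxazolo[3,2-a]pyridin-5-one | CC(C)[C@H]1CO[C@]2(C)CCCC(=O)N12 | intermediate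
8 | lithium enolate of 7 | CC(C)[C@H]1CO[C@]2(C)CCC=C([O-])N12.[Li+] | intermediate (not isolated)
9 | (3S,8aR)-6,8a-dimethyl-3-(propan-2-yl)hexahydro-5H-oxazolo[3,2-a]pyridin-5-one, C6 epimers | CC(C)[C@H]1CO[C@]2(C)CCC(C)C(=O)N12 | intermediate
10 | lithium enolate of 9 | CC(C)[C@H]1CO[C@]2(C)CCC(C)=C([O-])N12.[Li+] | intermediate (not isolated)
11 | (3S,6R,8aR)-6,8a-dimethyl-3-(propan-2-yl)-6-(2,3,5,6-tetramethoxybenzyl)hexahydro-5H-oxazolo[3,2-a]pyridin-5-one | CC(C)[C@H]1CO[C@]2(C)CC[C@](C)(Cc3c(OC)c(OC)cc(OC)c3OC)C(=O)N12 | intermediate
12 | lithium alkoxide of the C5 methyl hemiaminal of 11 (C5 configuration open) | CC(C)[C@H]1CO[C@]2(C)CC[C@](C)(Cc3c(OC)c(OC)cc(OC)c3OC)C(C)([O-])N12.[Li+] | intermediate (not isolated)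
13 | (3R)-3-methyl-3-(2,3,5,6-tetramethoxybenzyl)heptane-2,6-dione | CC(=O)CC[C@](C)(Cc1c(OC)c(OC)cc(OC)c1OC)C(C)=O | intermediate
14 | (4R)-3,4-dimethyl-4-(2,3,5,6-tetramethoxybenzyl)cyclohex-2-en-1-one | COc1cc(OC)c(OC)c(C[C@@]2(C)CCC(=O)C=C2C)c1OC | intermediate
15 | lithium cross-conjugated dienolate of 14 | COc1cc(OC)c(OC)c(C[C@@]2(C)CC=C([O-])C=C2C)c1OC.[Li+] | intermediate (not isolated)
16 | trimethylsilyl dienol ether of 14 | COc1cc(OC)c(OC)c(C[C@@]2(C)CC=C(O[Si](C)(C)C)C=C2C)c1OC | intermediate (not isolated)
17 | (4S)-3,4-dimethyl-4-(2,3,5,6-tetramethoxybenzyl)cyclohexa-2,5-dien-1-one | COc1cc(OC)c(OC)c(C[C@@]2(C)C=CC(=O)C=C2C)c1OC | intermediate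
18 | pent-4-en-2-one | CC(=O)CC=C | starting material
19 | tert-butyl(dimethyl)[(2Z)-penta-2,4-dien-2-yloxy]silane | C=C/C=C(/C)O[Si](C)(C)C(C)(C)C | intermediate
20 | cis-fused Diels–Alder adduct: C4 silyloxy, C2=C3, C6 ketone, C7=C8; H5, H10, C11 and OSi on one face | COc1cc(OC)c(OC)c(C[C@@]2(C)[C@@H]3CC=C[C@@](C)(O[Si](C)(C)C(C)(C)C)[C@@H]3C(=O)C=C2C)c1OC | intermediate
21 | dihydro adduct: as 20 with C2–C3 saturated | COc1cc(OC)c(OC)c(C[C@@]2(C)[C@@H]3CCC[C@@](C)(O[Si](C)(C)C(C)(C)C)[C@@H]3C(=O)C=C2C)c1OC | intermediate
22 | cross-conjugated dienone: C4=C5, C6 ketone, C7=C8; H10 cis to C11 | COc1cc(OC)c(OC)c(C[C@@]2(C)[C@@H]3CCCC(C)=C3C(=O)C=C2C)c1OC | intermediate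
23 | (8S,9R,10S) C4=C5 enone with C8 set; C8 and C9 methyl groups cis | COc1cc(OC)c(OC)c(C[C@@]2(C)[C@@H]3CCCC(C)=C3C(=O)C[C@@H]2C)c1OC | intermediate
24 | lithium C5=C6 enolate with C4 gem-dimethyl group | COc1cc(OC)c(OC)c(C[C@@]2(C)[C@@H]3CCCC(C)(C)C3=C([O-])C[C@@H]2C)c1OC.[Li+] | intermediate (not isolated)
25 | (8S,9R,10S) C5=C6 enol triflate | COc1cc(OC)c(OC)c(C[C@@]2(C)[C@@H]3CCCC(C)(C)C3=C(OS(=O)(=O)C(F)(F)F)C[C@@H]2C)c1OC | intermediate
26 | 3-{[(1R,2S,8aS)-1,2,5,5-tetramethyl-1,2,3,5,6,7,8,8a-octahydronaphthalen-1-yl]methyl}-1,2,4,5-tetramethoxybenzene | COc1cc(OC)c(OC)c(C[C@@]2(C)[C@@H]3CCCC(C)(C)C3=CC[C@@H]2C)c1OC | intermediate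
27 | 2,5-dimethoxy-3-(decalinylmethyl)-1,4-benzoquinone, decalin as in 26 | COC1=CC(=O)C(OC)=C(C[C@@]2(C)[C@@H]3CCCC(C)(C)C3=CC[C@@H]2C)C1=O | intermediate
28 | 2-hydroxy-5-methoxy-3-(decalinylmethyl)-1,4-benzoquinone, decalin as in 26 | COC1=CC(=O)C(O)=C(C[C@@]2(C)[C@@H]3CCCC(C)(C)C3=CC[C@@H]2C)C1=O | intermediate
29 | 3-methylbutan-1-amine | CC(C)CCN | starting material
30 | nakijiquinone M | CC(C)CCNC1=CC(=O)C(O)=C(C[C@@]2(C)[C@@H]3CCCC(C)(C)C3=CC[C@@H]2C)C1=O | target

## Step count and risks

Total: 18 steps. Longest linear sequence: 15 steps (steps 3–8 and 10–18 from 5 and 6; the arene branch through steps 1, 2, 5–8 and 10–18 is equally long).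

Least certain steps:

**Step 10 (key step).** The diene terminus carries two substituents and C10 lies beside the quaternary C9, so the cycloaddition may be slow. The Lewis acid may then divert the reaction to a stepwise Mukaiyama–Michael addition that stops at an open-chain product, or hydrolyse the diene. Discrimination between the benzyl and methyl faces may be incomplete, and the adduct may lose silanol in the flask. Fallback: from 17, CuBr·SMe2-catalysed 1,4-addition of [3-(2-methyl-1,3-dioxolan-2-yl)propyl]magnesium bromide at the unsubstituted β-carbon, anti to the benzyl group, would give after protonation the ketal enone F1. Aqueous acid would free the methyl ketone F2, and base-mediated aldol condensation of C5 onto the side-chain ketone would close ring A and give 22 directly. Steps 11 and 12 are then not needed. This keeps the C1–C10 and C4–C5 bonds but forms them one after the other.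

**Step 13.** Hydrogenation may continue into the C4=C5 alkene, or hydrogen may be delivered to the lower face if the half-chair with an axial benzyl group reacts faster, giving the C8 epimer. Fallback: from 22, reduction with lithium in liquid ammonia (THF, one equivalent of t-BuOH) would go by electron transfer to the less substituted enone and axial protonation at C8, which favours the equatorial methyl group. This forms the lithium dienolate F3, and protonation at C7 on quenching returns 23.

**Step 7.** Ring closure may run the other way, with the methyl group of the hindered ketone attacking the unhindered ketone, giving the 3,6,6-trisubstituted cyclohexenone. Fallback: from 11, reduction with NaAlH2(OCH2CH2OMe)2 gives the carbinolamine F4, and buffered hydrolysis gives the keto aldehyde F5. Only the ketone of F5 can enolise towards the aldehyde, so base-mediated aldol condensation gives (4R)-4-methyl-4-(2,3,5,6-tetramethoxybenzyl)cyclohex-2-en-1-one F6 without ambiguity. Conjugate methylation with Me2CuLi and Me3SiCl gives the silyl enol ether F7, and dehydrogenation with Pd(OAc)2 returns 14.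

**Step 14.** Addition of the cuprate to the tetrasubstituted enone may be slow, and the hindered, copper-bearing enolate beside the new gem-dimethyl group may be sulfonylated incompletely, so that the ketone is recovered and the regiochemistry lost. Fallback: from 23, conjugate addition of Me2CuLi in the presence of Me3SiCl gives the trimethylsilyl enol ether F8, which is isolated. Cleavage with MeLi regenerates the copper-free lithium enolate 24, and sulfonylation as before gives 25.

## Further compounds

F1 | step 10 | 3,4-dimethyl-5-[3-(2-methyl-1,3-dioxolan-2-yl)propyl]-4-(2,3,5,6-tetramethoxybenzyl)cyclohex-2-en-1-one, side chain cis to the C4 methyl group | COc1cc(OC)c(OC)c(C[C@@]2(C)[C@H](CCCC3(C)OCCO3)CC(=O)C=C2C)c1OC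
F2 | step 10 | 3,4-dimethyl-5-(4-oxopentyl)-4-(2,3,5,6-tetramethoxybenzyl)cyclohex-2-en-1-one, configuration as F1 | COc1cc(OC)c(OC)c(C[C@@]2(C)[C@H](CCCC(C)=O)CC(=O)C=C2C)c1OC
F3 | step 13 | lithium cross-conjugated dienolate of 23 | COc1cc(OC)c(OC)c(C[C@@]2(C)[C@@H]3CCCC(C)=C3C([O-])=C[C@@H]2C)c1OC.[Li+]
F4 | step 7 | carbinolamine from reduction of 11 (C5 configuration open) | CC(C)[C@H]1CO[C@]2(C)CC[C@](C)(Cc3c(OC)c(OC)cc(OC)c3OC)C(O)N12
F5 | step 7 | (2R)-2-methyl-5-oxo-2-(2,3,5,6-tetramethoxybenzyl)hexanal | CC(=O)CC[C@](C)(Cc1c(OC)c(OC)cc(OC)c1OC)C=O
F6 | step 7 | (4R)-4-methyl-4-(2,3,5,6-tetramethoxybenzyl)cyclohex-2-en-1-one | COc1cc(OC)c(OC)c(C[C@@]2(C)CCC(=O)C=C2)c1OC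
F7 | step 7 | {[(4R)-3,4-dimethyl-4-(2,3,5,6-tetramethoxybenzyl)cyclohex-1-en-1-yl]oxy}trimethylsilane, C3 epimers | COc1cc(OC)c(OC)c(C[C@@]2(C)CCC(O[Si](C)(C)C)=CC2C)c1OC
F8 | step 14 | trimethylsilyl C5=C6 enol ether with C4 gem-dimethyl group | COc1cc(OC)c(OC)c(C[C@@]2(C)[C@@H]3CCCC(C)(C)C3=C(O[Si](C)(C)C)C[C@@H]2C)c1OC
A1 | alternative 1 | 1,2,4,5-tetramethoxy-3-[(2E,6E)-3,7,11-trimethyldodeca-2,6,10-trien-1-yl]benzene | COc1cc(OC)c(OC)c(C/C=C(\C)CC/C=C(\C)CCC=C(C)C)c1OC
A2 | alternative 1 | 11-(2,3,5,6-tetramethoxyphenyl)drim-7-ene | COc1cc(OC)c(OC)c(C[C@H]2C(C)=CC[C@H]3C(C)(C)CCC[C@]23C)c1OC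
A3 | alternative 2 | 6-(6,6-dimethylcyclohex-1-en-1-yl)-4-methyl-3-(2,3,5,6-tetramethoxybenzyl)tetrahydro-2H-pyran-2-one, 4-methyl trans to the 6-cyclohexenyl group, C3 open | O=C1O[C@@H](C2=CCCCC2(C)C)C[C@H](C)C1Cc1c(OC)c(OC)cc(OC)c1OC
A4 | alternative 2 | decalin C9 carboxylic acid | COc1cc(OC)c(OC)c(C[C@@]2(C(=O)O)[C@@H]3CCCC(C)(C)C3=CC[C@@H]2C)c1OC
A5 | alternative 3 | 4-[(Z)-2-ethoxyvinyl]-4-hydroxy-3-methoxy-2-(decalinylmethyl)cyclobut-2-en-1-one, decalin as in 26, carbinol centre open | CCO/C=C\C1(O)C(OC)=C(C[C@@]2(C)[C@@H]3CCCC(C)(C)C3=CC[C@@H]2C)C1=O
A6 | alternative 3 | 5-ethoxy-2-methoxy-3-(decalinylmethyl)hydroquinone | CCOc1cc(O)c(OC)c(C[C@@]2(C)[C@@H]3CCCC(C)(C)C3=CC[C@@H]2C)c1O
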